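**Plan**

- Retrosynthesis: the benzene ring is opened first at the two bonds of C1 (the carbon bearing CO2Me), to C2 (aldol) and to C6 (Claisen). This removes C1 and its ester as methyl acetate and leaves a 6-icosyl-4-methoxy-2-pyrone. The CH2–CH2 bond between the ring-bound methylene and the C19 chain is cut next, giving 4-methoxy-6-methyl-2-pyrone and a nonadecyl halide.
- Forward: bromide 1 is converted into iodide 2. Pyrone 3 is deprotonated at its 6-methyl group to trienolate 4, which is alkylated by 2 to give pyrone 5 (chain joined). The pyrone ring of 5 is then turned into the benzene ring of 7 by addition of methyl acetate enolate at the lactone carbonyl, ring opening to 6 and aldol closure; the ring oxygen leaves as water.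
- Enabling feature: in the 2-pyrone ring the 6-CH3 is conjugated through C6=C5 and C4=C3 with the lactone C2=O, so it is the acidic, nucleophilic carbon. Pyrone C2=O, C4–OMe and C6 map onto arene C6–OH, C4–OMe and C2, so the two ring oxygens never have to be told apart.
- Stereochemistry: the target has no stereocentre and no stereogenic double bond; nothing has to be controlled.

Key step: step 2

Assumption: 1, 3, methyl acetate, sodium iodide and a commercial solution of LDA are purchased; "icosyl" denotes the unbranched C20 chain of the target.

**Route**

Step 1
Reactants: 1 1-bromononadecane
Product: 2 1-iodononadecane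
Conditions: NaI (3 equiv), 2-butanone, reflux
Reagents that add atoms: sodium iodide, [Na+].[I-]
Why: Finkelstein halide exchange (SN2 at a primary carbon) is driven by precipitation of sodium bromide and should supply the more reactive electrophile needed for the delocalised anion of step 2.

Step 2
Reactants: 3 4-methoxy-6-methyl-2H-pyran-2-one; 2 1-iodononadecane
Product: 5 6-icosyl-4-methoxy-2H-pyran-2-one, via lithiated pyrone 4 (not isolated)
Conditions: LDA (1.3 equiv), 3 (1.35 equiv), THF, −78 °C; DMPU; then 2 (1.0 equiv) in THF, −78 → −20 °C
Reagents that add atoms: none
Why: LDA removes a proton from the 6-CH3 of 3, and the lithium trienolate 4, delocalised over the exocyclic carbon, C5, C3 and the lactone oxygen, displaces iodide from 2 through its exocyclic CH2 terminus in an SN2 reaction, which forms the CH2–CH2 bond between the C19 chain and the methylene that ends up on the arene. The closest known reaction type is the vinylogous alkylation of extended enolates, that is the lateral metalation and alkylation of 6-methyl-2-pyrones and of o-toluates. No ring is closed and no stereocentre is formed. The step needs site selectivity (exocyclic carbon against C3, C5 and oxygen) and monoalkylation. Attack through the exocyclic terminus is the only mode that restores the conjugated pyrone ring, and the amide base at −78 °C with a short ageing period should deliver the fully delocalised methyl-derived anion and not the C3-lithio species. Keeping 3 and LDA in slight excess over 2 and the temperature at or below −20 °C should limit proton transfer from 5 to 4, second alkylation and self-condensation of the anion.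

Step 3
Reactants: 5 6-icosyl-4-methoxy-2H-pyran-2-one
Product: 7 methyl 2-hydroxy-6-icosyl-4-methoxybenzoate, via ring-opened keto ester 6 (not isolated)
Conditions: MeOAc (3.3 equiv), LDA (3.0 equiv), THF, −78 °C; then 5 in THF, −78 → 0 °C; AcOH (3 equiv); then K2CO3 (0.2 equiv), MeOH, 40 °C
Reagents that add atoms: methyl acetate, CC(=O)OC
Why: Proposed new method: the lithium enolate of methyl acetate should add to the lactone carbonyl (pyrone C2) in a Claisen-type C-acylation, and the tetrahedral intermediate should expel the enolate oxygen on pyrone C6, so that the ring opens to the dianion of 6, in which the former ring double bond keeps C3 and C6 of the chain cis; after buffering with acetic acid, catalytic carbonate should generate the β-keto ester enolate at C2 of 6, which attacks the C7 ketone (6-enolexo-exo-trig aldol), and loss of water with enolisation gives the benzene ring, whose aromaticity makes the sequence irreversible, while the mild base keeps the alternative Claisen closure of C6 onto the ester slow; the closest known reaction types are the acylation of ester enolates and of laterally lithiated toluates by lactone carbonyls, and the biomimetic aldol aromatisation of 3,5,7-trioxo esters to resorcylates.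

**Compound list**

1 | 1-bromononadecane | CCCCCCCCCCCCCCCCCCCBr | starting material
2 | 1-iodononadecane | CCCCCCCCCCCCCCCCCCCI | intermediate
3 | 4-methoxy-6-methyl-2H-pyran-2-one | CC1=CC(OC)=CC(=O)O1 | starting material
4 | lithium 4-methoxy-6-methylidene-6H-pyran-2-olate (lithiated pyrone) | [Li+].C=C1C=C(OC)C=C([O-])O1 | intermediate
5 | 6-icosyl-4-methoxy-2H-pyran-2-one | CCCCCCCCCCCCCCCCCCCCC1=CC(OC)=CC(=O)O1 | intermediate
6 | methyl (4E)-5-methoxy-3,7-dioxoheptacos-4-enoate (ring-opened keto ester) | COC(=O)CC(=O)/C=C(/OC)CC(=O)CCCCCCCCCCCCCCCCCCCC | intermediate
7 | methyl 2-hydroxy-6-icosyl-4-methoxybenzoate | CCCCCCCCCCCCCCCCCCCCc1cc(OC)cc(O)c1C(=O)OC | target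

**Summary**

Total step count: 3. Longest linear sequence: 3 steps (1 → 2 → 5 → 7).

**Steps most likely to fail**

Step 3 (Proposed new method). The ester enolate may take a proton from the chain CH2 next to the pyrone ring, or from C3, instead of adding to the deactivated lactone carbonyl, so that 5 is returned. The open chain may also close in the Claisen sense, or back to an oxygen heterocycle, instead of the aldol sense. The fallback uses known chemistry and leaves the pyrone strategy; it sets out from 2 and comes back to the route at 7. Purchased methyl 2,4-dimethoxy-6-methylbenzoate F1 would be laterally lithiated (LDA, THF, −78 °C) and alkylated with 2 to give methyl 2-icosyl-4,6-dimethoxybenzoate F2, which forms the same CH2–CH2 bond on the finished arene. Boron trichloride (CH2Cl2, −78 → 0 °C) should then cleave only the methyl ether ortho to the ester, through chelation to the carbonyl, and give 7.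

Step 2. The SN2 reaction of the poorly soluble C19 iodide may be too slow at the temperatures the anion tolerates, so that the anion self-condenses on warming. Proton exchange between 4 and 5 may lead to double alkylation, and metalation at C3 may compete. The fallback replaces the substitution by a carbonyl addition; it sets out from 2 and 3 and comes back at 5. Kornblum oxidation of 2 (DMSO, NaHCO3, 110 °C) would give nonadecanal F3. Anion 4 (from 3, LDA, THF, −78 °C) should add to it rapidly to give racemic 6-(2-hydroxyicosyl)-4-methoxy-2H-pyran-2-one F4. Dehydration (cat. TsOH, toluene, reflux) would give 6-[(E)-icos-1-en-1-yl]-4-methoxy-2H-pyran-2-one F5. Hydrogenation of the side-chain alkene alone (H2, 1 atm, Pd/C, EtOAc, stopped after one equivalent) should give 5.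

Step 1. Halide exchange may stop short because the waxy bromide dissolves poorly, leaving a bromide and iodide mixture that is hard to separate. The fallback makes the iodide from the alcohol instead; it sets out from purchased nonadecan-1-ol F6 in place of 1 and comes back at 2. Appel-type iodination of F6 (I2, PPh3, imidazole, CH2Cl2, 0 → 23 °C) should give 2.

**Further compounds**

F1 | step 3 | methyl 2,4-dimethoxy-6-methylbenzoate | COC(=O)c1c(C)cc(OC)cc1OC
F2 | step 3 | methyl 2-icosyl-4,6-dimethoxybenzoate | CCCCCCCCCCCCCCCCCCCCc1cc(OC)cc(OC)c1C(=O)OC
F3 | step 2 | nonadecanal | CCCCCCCCCCCCCCCCCCC=O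
F4 | step 2 | 6-(2-hydroxyicosyl)-4-methoxy-2H-pyran-2-one (racemic) | CCCCCCCCCCCCCCCCCCC(O)CC1=CC(OC)=CC(=O)O1
F5 | step 2 | 6-[(E)-icos-1-en-1-yl]-4-methoxy-2H-pyran-2-one | CCCCCCCCCCCCCCCCCC/C=C/C1=CC(OC)=CC(=O)O1
F6 | step 1 | nonadecan-1-ol | CCCCCCCCCCCCCCCCCCCO
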